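**Retrosynthetic overview**
1. Target 14 is 3,5,7,8-tetramethoxy-2-(2-methoxyphenyl)chromen-4-one; the last step is O-methylation of the 5,7-diol 13.
2. Feature used: ring A carries oxygen on C5 and C7 in a 1,3-relationship next to the C8 methoxy group (acylphloroglucinol pattern). The C5–C6 bond is therefore cut, so that C5 becomes an ester carbon on C3 of a 4-pyranone (ring C) and C6–C7–C8 a CH(OMe)COCH3 chain on its C2 (compound 11).
3. 11 comes from pyranone 9 by acetylation of its lateral CH2OMe carbanion with amide 10, so the C8 methoxy group is present from the start.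
4. Ring C (9) is cut at C3–C4 and O1–C6: C-acylation of methyl 4-methoxyacetoacetate 6 by β-chloroacryloyl chloride 7, then displacement of the vinylic chloride by the enol oxygen. 7 derives from ketone 3 (Grignard reagent 1 plus amide 2) by chloroformylation and oxidation.
5. Ring order: ring B is bought, ring C is closed in step 4, ring A is closed last in step 6.

Key step: step 6

Remark: compounds 4, 5, 7 and 8 are expected as mixtures of alkene isomers, which converge in step 4 because the vinylic chloride is displaced by addition–elimination, so their SMILES carry no double-bond descriptor. Compounds 11 and 12 are racemic at one enolisable centre that is erased in step 6, and the target has no stereocentre.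

**Step 1**
Reactants: 1 2-methoxyphenylmagnesium bromide; 2 N,2-dimethoxy-N-methylacetamide
Product: 3 2-methoxy-1-(2-methoxyphenyl)ethan-1-one
Conditions: THF, 0 °C to rt; then aq. HCl
Reagents that add atoms: none
Why: In this Weinreb ketone synthesis the aryl Grignard reagent adds once to the N-methoxy-N-methylamide to give a magnesium-chelated tetrahedral adduct that releases the α-methoxy ketone only on acidic work-up, so over-addition is excluded.

**Step 2**
Reactants: 3 2-methoxy-1-(2-methoxyphenyl)ethan-1-one
Product: 4 3-chloro-2-methoxy-3-(2-methoxyphenyl)prop-2-enal (mixture of alkene isomers)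
Conditions: POCl3, DMF, 0 to 60 °C; then ice-water
Reagents that add atoms: N,N-dimethylformamide, CN(C)C=O; phosphoryl chloride, O=P(Cl)(Cl)Cl; water, O
Why: In this Vilsmeier–Haack–Arnold chloroformylation the chloroiminium salt formylates the only enolisable carbon (CH2OMe) and the ketone oxygen is exchanged for chloride, so hydrolysis should give the β-chloro enal, while the acyl-deactivated anisole ring should stay unformylated.

**Step 3**
Reactants: 4 3-chloro-2-methoxy-3-(2-methoxyphenyl)prop-2-enal
Product: 5 3-chloro-2-methoxy-3-(2-methoxyphenyl)prop-2-enoic acid (mixture of alkene isomers)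
Conditions: NaClO2, NaH2PO4, 2-methyl-2-butene, t-BuOH/H2O, rt
Reagents that add atoms: sodium chlorite, [Na+].[O-]Cl=O
Why: The Pinnick oxidation converts the enal into the acid under buffered conditions that should leave the vinylic chloride and the enol ether untouched, with 2-methyl-2-butene removing the hypochlorous acid that is formed.

**Step 4**
Reactants: 5 3-chloro-2-methoxy-3-(2-methoxyphenyl)prop-2-enoic acid; 6 methyl 4-methoxy-3-oxobutanoate
Product: 9 methyl 5-methoxy-2-(methoxymethyl)-6-(2-methoxyphenyl)-4-oxo-4H-pyran-3-carboxylate, via acid chloride 7 (not isolated), via C-acylated keto ester 8 (not isolated)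
Conditions: (COCl)2, cat. DMF, CH2Cl2, 0 °C to rt, evaporate; then 6, MgCl2, pyridine, CH2Cl2, 0 °C to rt; then Et3N, MeCN, 60 °C
Reagents that add atoms: none
Why: The acid chloride made with oxalyl chloride should C-acylate the chelated magnesium enolate of the β-keto ester (MgCl2/amine soft enolisation), and the enol oxygen of the methoxyacetyl group then displaces the vinylic chloride by 6-endo addition–elimination, the closure known from chromone formation from 2-hydroxyaryl β-chlorovinyl ketones, so both alkene isomers converge on the 4-pyranone.

**Step 5**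
Reactants: 9 methyl 5-methoxy-2-(methoxymethyl)-6-(2-methoxyphenyl)-4-oxo-4H-pyran-3-carboxylate; 10 N-methoxy-N-methylacetamide
Product: 11 methyl 5-methoxy-2-(1-methoxy-2-oxopropyl)-6-(2-methoxyphenyl)-4-oxo-4H-pyran-3-carboxylate (racemic)
Conditions: LiN(SiMe3)2, THF, −78 °C; then 10, −78 to 0 °C; aq. NH4Cl
Reagents that add atoms: none
Why: The CH2OMe protons are vinylogous to both the C4 ketone and the C3 ester and are the only acidic protons, so the lithium dienolate should form cleanly and add through its exocyclic carbon to the N-methoxy-N-methylamide (Weinreb ketone synthesis), whose chelated adduct releases the ketone only on work-up and so prevents proton transfer from the more acidic product; the new stereocentre is formed racemic and is not needed.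

**Step 6**
Reactants: 11 methyl 5-methoxy-2-(1-methoxy-2-oxopropyl)-6-(2-methoxyphenyl)-4-oxo-4H-pyran-3-carboxylate
Product: 13 5,7-dihydroxy-3,8-dimethoxy-2-(2-methoxyphenyl)-4H-chromen-4-one, via cyclised trione 12 (not isolated)
Conditions: LiN(i-Pr)2 (3 equiv), THF, −78 °C to rt; then aq. HCl
Reagents that add atoms: none
Why: Proposed new method: the first equivalent of LiN(i-Pr)2 removes the C8 proton (flavone numbering), which lies between the side-chain ketone and the pyranone, the second deprotonates the terminal methyl group as in a β-diketone dianion, and this carbon (C6) adds to the carbonyl of the C3 ester (C5), after which loss of methoxide gives trione 12 and enolisation gives the diphenolate of 13. The closest known reactions are the base-mediated Claisen cyclisation of 2-(2-oxopropyl)benzoates to naphthalene-1,3-diols and of β-polyketo esters to acylphloroglucinols, neither of which has been run on a 4-pyranone-3-carboxylate. Ring A closes in the 6-exo-trig mode. No stereocentre is formed, and the racemic centre of 11 is erased on aromatisation. The step needs carbon rather than oxygen acylation and attack on the ester rather than on C4: attack on C4 would require a bridge across the planar pyranone, and closure through the enolate oxygen to an enol lactone is reversible in the presence of LiOMe, whereas carbon closure is made irreversible by aromatisation.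

**Step 7**
Reactants: 13 5,7-dihydroxy-3,8-dimethoxy-2-(2-methoxyphenyl)-4H-chromen-4-one
Product: 14 3,5,7,8-tetramethoxy-2-(2-methoxyphenyl)-4H-chromen-4-one
Conditions: Me2SO4 (excess), K2CO3, acetone, reflux
Reagents that add atoms: dimethyl sulfate, COS(=O)(=O)OC
Why: In this Williamson O-methylation the acidic 7-OH should react readily and the hydrogen-bonded 5-OH should follow with excess reagent at prolonged reflux, conditions under which the existing methyl ethers and the pyranone are inert.

**Compound list**
1 | 2-methoxyphenylmagnesium bromide | COc1ccccc1[Mg]Br | starting material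
2 | N,2-dimethoxy-N-methylacetamide | COCC(=O)N(C)OC | starting material
3 | 2-methoxy-1-(2-methoxyphenyl)ethan-1-one | COCC(=O)c1ccccc1OC | intermediate
4 | 3-chloro-2-methoxy-3-(2-methoxyphenyl)prop-2-enal (mixture of alkene isomers) | COc1ccccc1C(Cl)=C(OC)C=O | intermediate
5 | 3-chloro-2-methoxy-3-(2-methoxyphenyl)prop-2-enoic acid (mixture of alkene isomers) | COc1ccccc1C(Cl)=C(OC)C(=O)O | intermediate
6 | methyl 4-methoxy-3-oxobutanoate (methyl 4-methoxyacetoacetate) | COCC(=O)CC(=O)OC | starting material
7 | 3-chloro-2-methoxy-3-(2-methoxyphenyl)prop-2-enoyl chloride (formed in the flask) | COc1ccccc1C(Cl)=C(OC)C(Cl)=O | intermediate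
8 | methyl 2-[3-chloro-2-methoxy-3-(2-methoxyphenyl)prop-2-enoyl]-4-methoxy-3-oxobutanoate (formed in the flask) | COCC(=O)C(C(=O)OC)C(=O)C(OC)=C(Cl)c1ccccc1OC | intermediate
9 | methyl 5-methoxy-2-(methoxymethyl)-6-(2-methoxyphenyl)-4-oxo-4H-pyran-3-carboxylate | COCc1oc(-c2ccccc2OC)c(OC)c(=O)c1C(=O)OC | intermediate
10 | N-methoxy-N-methylacetamide | CC(=O)N(C)OC | starting material
11 | methyl 5-methoxy-2-(1-methoxy-2-oxopropyl)-6-(2-methoxyphenyl)-4-oxo-4H-pyran-3-carboxylate (racemic) | COC(=O)c1c(C(OC)C(C)=O)oc(-c2ccccc2OC)c(OC)c1=O | intermediate
12 | 3,8-dimethoxy-2-(2-methoxyphenyl)-6H-chromene-4,5,7(8H)-trione (racemic, formed in the flask) | COc1ccccc1-c1oc2c(c(=O)c1OC)C(=O)CC(=O)C2OC | intermediate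
13 | 5,7-dihydroxy-3,8-dimethoxy-2-(2-methoxyphenyl)-4H-chromen-4-one | COc1ccccc1-c1oc2c(OC)c(O)cc(O)c2c(=O)c1OC | intermediate
14 | 3,5,7,8-tetramethoxy-2-(2-methoxyphenyl)-4H-chromen-4-one | COc1ccccc1-c1oc2c(OC)c(OC)cc(OC)c2c(=O)c1OC | target

**Totals**
Total step count: 7.
Longest linear sequence: 7 steps (1 → 3 → 4 → 5 → 9 → 11 → 13 → 14); compounds 2, 6 and 10 enter as bought reagents.

**Steps most likely to fail**

Step 6. The closure may run through the enolate oxygen to an enol lactone instead of through carbon. It may also stall because the first negative charge is delocalised into the C3 ester and lowers its electrophilicity, or because the side chain sits in the rotamer that points the methyl group away from the ester. The fallback uses known chemistry, sets out from acid 5 and comes back at target 14. Acid 5 is converted into acid chloride 7 as in step 4 and used in a Friedel–Crafts acylation of commercial 1,2,3,5-tetramethoxybenzene (AlCl3, CH2Cl2, 0 °C to rt) to give 3-chloro-2-methoxy-3-(2-methoxyphenyl)-1-(2,3,4,6-tetramethoxyphenyl)prop-2-en-1-one F1. In the same flask AlCl3 is expected to cleave the chelated ortho methoxy group that is flanked by the carbonyl and a second methoxy group, giving 3-chloro-1-(2-hydroxy-3,4,6-trimethoxyphenyl)-2-methoxy-3-(2-methoxyphenyl)prop-2-en-1-one F2. K2CO3 in refluxing acetone should then close ring C by displacement of the vinylic chloride by the phenoxide, which gives 14 directly. Ring A is then bought instead of built, and steps 5 to 7 are not needed.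

Step 4. The enolate may be acylated on oxygen, the triacylmethane may lose its methoxyacetyl group, or the ring closure at the tetrasubstituted chloroalkene may be slow. The fallback sets out from 6 and comes back at 9. The dianion of 6 (NaH, then n-BuLi, THF, 0 °C) is aroylated at its C4 carbon with methyl 2-methoxybenzoate to give methyl 4-methoxy-5-(2-methoxyphenyl)-3,5-dioxopentanoate F3. Knoevenagel condensation of the C2 methylene group with methoxyacetaldehyde (piperidinium acetate, toluene, water removal) should give methyl 4-methoxy-2-(2-methoxyethylidene)-5-(2-methoxyphenyl)-3,5-dioxopentanoate F4. Its aryl ketone enol should add 6-endo to the new alkene to give methyl 5-methoxy-2-(methoxymethyl)-6-(2-methoxyphenyl)-4-oxo-3,4-dihydro-2H-pyran-3-carboxylate F5 (mixture of diastereomers). DDQ in hot dioxane then dehydrogenates C2–C3 to give 9. This path needs no acid chloride and forms the O1–C2 bond by oxa-Michael addition instead of vinylic substitution.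

Step 5. The stabilised dienolate may add too slowly to the amide, or may attack the ester of a second molecule. The fallback sets out from 6 and comes back at 11, and it puts the acetyl group in before ring C is made. The dianion of 6 (NaH, then n-BuLi, THF, 0 °C) is acetylated at C4 with amide 10 to give methyl 4-methoxy-3,5-dioxohexanoate F6. C-acylation of its C2 methylene carbon, the less hindered of the two acidic positions, with acid chloride 7 (from 5 as in step 4; MgCl2, pyridine, CH2Cl2) should give methyl 2-[3-chloro-2-methoxy-3-(2-methoxyphenyl)prop-2-enoyl]-4-methoxy-3,5-dioxohexanoate F7, which is not isolated. Et3N in warm MeCN should close the pyranone through the C3 enol oxygen to give 11.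

**Further compounds**
F1 | step 6 | 3-chloro-2-methoxy-3-(2-methoxyphenyl)-1-(2,3,4,6-tetramethoxyphenyl)prop-2-en-1-one | COc1ccccc1C(Cl)=C(OC)C(=O)c1c(OC)c(OC)c(OC)cc1OC
F2 | step 6 | 3-chloro-1-(2-hydroxy-3,4,6-trimethoxyphenyl)-2-methoxy-3-(2-methoxyphenyl)prop-2-en-1-one | COc1ccccc1C(Cl)=C(OC)C(=O)c1c(O)c(OC)c(OC)cc1OC
F3 | step 4 | methyl 4-methoxy-5-(2-methoxyphenyl)-3,5-dioxopentanoate | COc1ccccc1C(=O)C(OC)C(=O)CC(=O)OC
F4 | step 4 | methyl 4-methoxy-2-(2-methoxyethylidene)-5-(2-methoxyphenyl)-3,5-dioxopentanoate | COCC=C(C(=O)OC)C(=O)C(OC)C(=O)c1ccccc1OC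
F5 | step 4 | methyl 5-methoxy-2-(methoxymethyl)-6-(2-methoxyphenyl)-4-oxo-3,4-dihydro-2H-pyran-3-carboxylate | COCC1OC(-c2ccccc2OC)=C(OC)C(=O)C1C(=O)OC
F6 | step 5 | methyl 4-methoxy-3,5-dioxohexanoate | CC(=O)C(OC)C(=O)CC(=O)OC
F7 | step 5 | methyl 2-[3-chloro-2-methoxy-3-(2-methoxyphenyl)prop-2-enoyl]-4-methoxy-3,5-dioxohexanoate | CC(=O)C(OC)C(=O)C(C(=O)OC)C(=O)C(OC)=C(Cl)c1ccccc1OC
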